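**Retrosynthetic overview**
1. Ring A (the chlorinated resorcinol ring) is bought; its carboxyl group and chlorine are put on in one oxidation.
2. Key disconnection: the lactone O–C3 bond of ring B (pyranone) and the O–C2' bond of ring C (oxolane) are opened together, back to one acyclic hydroxy epoxy dienyl keto acid.
3. That acid is cut at C4–C3 into an o-toluic acid dianion (fragment 1) and a dienyl Weinreb amide (fragment 2); union and both ring closures run in one flask.
4. Fragment 2 holds all stereocentres: the carbinol from a chiral-pool epoxide, C2'/C3' from a catalyst-controlled trans epoxide (C2' inverted on ring closure); the E,E-diene comes from two Wittig reactions.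
5. Ring order: A (bought) → B and C together → desilylation.

Assumption: the target is read as the (2S,3R,5R)-oxolane with a (1E,3E)-diene; LiN(iPr)2, LiN(SiMe3)2, CH2=CHMgBr and Bu4NF are used as purchased solutions.

**Route**

Step 1
Reactants: 1 2,4-dihydroxy-6-methylbenzaldehyde
Product: 2 3-chloro-4,6-dihydroxy-2-methylbenzoic acid
Conditions: NaClO2 (1.05 equiv), NH2SO3H (1.1 equiv), THF/H2O, 0 °C to rt, no chlorine scavenger
Reagents that add atoms: sodium chlorite [Na+].[O-]Cl=O
Why: Lindgren–Pinnick chlorite oxidation of the aldehyde releases one equivalent of HOCl, which without a scavenger chlorinates the activated ring at C3 (ortho to the methyl, para to the chelated OH), the same site that electrophilic chlorination of this aldehyde is known to take; no stereocentre.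

Step 2
Reactants: 2 3-chloro-4,6-dihydroxy-2-methylbenzoic acid
Product: 4 bis-silyl acid 4,6-bis[(tert-butyldimethylsilyl)oxy]-3-chloro-2-methylbenzoic acid, via tris-silyl ester 3 (not isolated)
Conditions: TBSCl (3.5 equiv), imidazole, DMF, rt to 40 °C; then AcOH/THF/H2O, rt
Reagents that add atoms: tert-butyldimethylsilyl chloride CC(C)(C)[Si](C)(C)Cl
Why: Exhaustive silylation followed by selective hydrolysis of the labile silyl ester is standard silyl ether protection and leaves an acid whose only acidic C–H after carboxylate formation is the benzylic methyl.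

Step 3
Reactants: 5 (R)-2-methyloxirane; 6 vinylmagnesium bromide
Product: 7 (2R)-pent-4-en-2-ol
Conditions: CuI (5 mol%), THF, −30 to 0 °C; then 1 M HCl
Reagents that add atoms: none
Why: CuI-catalysed Grignard opening of the epoxide at the unhindered CH2 terminus leaves the stereocentre untouched, so (R) is carried over from 5.

Step 4
Reactants: 7 (2R)-pent-4-en-2-ol; 8 (E)-but-2-enal
Product: 9 (2E,5R)-5-hydroxyhex-2-enal
Conditions: 8 (5 equiv), second-generation Grubbs catalyst RuCl2(=CHPh)(PCy3)(H2IMes) (3 mol%), CH2Cl2, 40 °C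
Reagents that add atoms: none
Why: Olefin cross-metathesis of a terminal alkene with an excess of the less reactive enal gives the E-enal with loss of propene, and the free homoallylic alcohol is tolerated.

Step 5
Reactants: 9 (2E,5R)-5-hydroxyhex-2-enal; 10 (triphenylphosphoranylidene)acetaldehyde
Product: 12 (2E)-3-[(2R,3R)-3-[(2R)-2-hydroxypropyl]oxiran-2-yl]prop-2-enal, via epoxy aldehyde 11 (not isolated)
Conditions: (S)-2-[bis(3,5-bis(trifluoromethyl)phenyl)(trimethylsilyloxy)methyl]pyrrolidine (10 mol%), 35% aq H2O2 (1.3 equiv), CH2Cl2, rt; Me2S to destroy residual H2O2; then 10 (1.3 equiv), rt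
Reagents that add atoms: hydrogen peroxide OO
Why: Jørgensen–Hayashi iminium/enamine epoxidation adds HOO– to C3 of the E-iminium on the face away from the diaryl(silyloxy)methyl group and the enamine closes the trans epoxide, giving (2S,3R) under catalyst control (derived from the standard facial model for this catalyst, with the remote carbinol as a spectator), and the very electrophilic epoxy aldehyde is trapped in the same flask by an E-selective stabilised-ylide Wittig reaction.

Step 6
Reactants: 12 (2E)-3-[(2R,3R)-3-[(2R)-2-hydroxypropyl]oxiran-2-yl]prop-2-enal; 13 N-methoxy-N-methyl-2-(triphenylphosphoranylidene)acetamide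
Product: 14 (2E,4E)-5-[(2R,3R)-3-[(2R)-2-hydroxypropyl]oxiran-2-yl]-N-methoxy-N-methylpenta-2,4-dienamide
Conditions: 13 (1.2 equiv), CH2Cl2, rt to 40 °C
Reagents that add atoms: none
Why: Wittig olefination with the amide-stabilised ylide is E-selective and neutral, so the epoxide, the free alcohol and the first E-alkene survive.

Step 7
Reactants: 4 4,6-bis[(tert-butyldimethylsilyl)oxy]-3-chloro-2-methylbenzoic acid; 14 (2E,4E)-5-[(2R,3R)-3-[(2R)-2-hydroxypropyl]oxiran-2-yl]-N-methoxy-N-methylpenta-2,4-dienamide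
Product: 19 6,8-bis[(tert-butyldimethylsilyl)oxy]-5-chloro-3-[(1E,3E)-4-[(2S,3R,5R)-3-hydroxy-5-methyloxolan-2-yl]buta-1,3-dien-1-yl]-1H-isochromen-1-one, via dilithio dianion 15 (not isolated), via lithium alkoxide 16 (not isolated), via tetrahedral adduct 17 (not isolated), via seco keto acid 18 (not isolated)
Conditions: 4 (1.3 equiv), LiN(iPr)2 (2.7 equiv), THF, −78 to 0 to −78 °C; add 14 (1.0 equiv) premixed with LiN(SiMe3)2 (1.0 equiv) in THF, −78 °C; AcOH, −78 °C to rt; cold aq citric acid wash, CH2Cl2; then CSA (0.3 equiv), 4 Å molecular sieves, CH2Cl2, 0 °C to rt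
Reagents that add atoms: none
Why: Proposed new method: carboxylate-directed lateral lithiation of the o-toluic acid (Creger-type dianion) and 1,2-addition to the Weinreb amide give a chelated adduct that stops at the ketone stage; on acidification the carboxyl adds to the dienyl ketone and dehydrates to the pyranone (the enol lactonisation known as a side reaction of resorcylate keto seco acids), while the secondary hydroxyl opens the acid-activated dienyl epoxide 5-endo at the allylic carbon by SN2 with inversion (the (R) epoxide carbon becomes C2'(S), C3' is retained, hence 2',3'-trans and 2',5'-cis); the closest known reactions are toluate-anion acylations by unsaturated Weinreb amides and acid-catalysed hydroxy vinyl epoxide cyclisations.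

Step 8
Reactants: 19 6,8-bis[(tert-butyldimethylsilyl)oxy]-5-chloro-3-[(1E,3E)-4-[(2S,3R,5R)-3-hydroxy-5-methyloxolan-2-yl]buta-1,3-dien-1-yl]-1H-isochromen-1-one
Product: 20 5-chloro-6,8-dihydroxy-3-[(1E,3E)-4-[(2S,3R,5R)-3-hydroxy-5-methyloxolan-2-yl]buta-1,3-dien-1-yl]-1H-isochromen-1-one
Conditions: Bu4NF (2.2 equiv), AcOH (2.5 equiv), THF, 0 °C
Reagents that add atoms: none
Why: Fluoride cleavage of the two aryl silyl ethers, buffered by AcOH, leaves the lactone, the dienyl oxolane and the secondary alcohol untouched and affects no stereocentre.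

**Compound list**

1 | 2,4-dihydroxy-6-methylbenzaldehyde | Cc1cc(O)cc(O)c1C=O | starting material
2 | 3-chloro-4,6-dihydroxy-2-methylbenzoic acid | Cc1c(Cl)c(O)cc(O)c1C(=O)O | intermediate
3 | tert-butyldimethylsilyl 4,6-bis[(tert-butyldimethylsilyl)oxy]-3-chloro-2-methylbenzoate | Cc1c(Cl)c(O[Si](C)(C)C(C)(C)C)cc(O[Si](C)(C)C(C)(C)C)c1C(=O)O[Si](C)(C)C(C)(C)C | intermediate
4 | 4,6-bis[(tert-butyldimethylsilyl)oxy]-3-chloro-2-methylbenzoic acid | Cc1c(Cl)c(O[Si](C)(C)C(C)(C)C)cc(O[Si](C)(C)C(C)(C)C)c1C(=O)O | intermediate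
5 | (R)-2-methyloxirane ((R)-propylene oxide) | C[C@@H]1CO1 | starting material
6 | vinylmagnesium bromide | C=C[Mg]Br | starting material
7 | (2R)-pent-4-en-2-ol | C[C@@H](O)CC=C | intermediate
8 | (E)-but-2-enal (crotonaldehyde) | C/C=C/C=O | starting material
9 | (2E,5R)-5-hydroxyhex-2-enal | C[C@@H](O)C/C=C/C=O | intermediate
10 | (triphenylphosphoranylidene)acetaldehyde | O=CC=P(c1ccccc1)(c1ccccc1)c1ccccc1 | starting material
11 | (2S,3R)-3-[(2R)-2-hydroxypropyl]oxirane-2-carbaldehyde | C[C@@H](O)C[C@H]1O[C@@H]1C=O | intermediate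
12 | (2E)-3-[(2R,3R)-3-[(2R)-2-hydroxypropyl]oxiran-2-yl]prop-2-enal | C[C@@H](O)C[C@H]1O[C@@H]1/C=C/C=O | intermediate
13 | N-methoxy-N-methyl-2-(triphenylphosphoranylidene)acetamide | CON(C)C(=O)C=P(c1ccccc1)(c1ccccc1)c1ccccc1 | starting material
14 | (2E,4E)-5-[(2R,3R)-3-[(2R)-2-hydroxypropyl]oxiran-2-yl]-N-methoxy-N-methylpenta-2,4-dienamide | C[C@@H](O)C[C@H]1O[C@@H]1/C=C/C=C/C(=O)N(C)OC | intermediate
15 | lithium 4,6-bis[(tert-butyldimethylsilyl)oxy]-3-chloro-2-(lithiomethyl)benzoate | [Li]Cc1c(Cl)c(O[Si](C)(C)C(C)(C)C)cc(O[Si](C)(C)C(C)(C)C)c1C(=O)O[Li] | intermediate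
16 | lithium (2R)-1-[(2R,3R)-3-[(1E,3E)-5-[methoxy(methyl)amino]-5-oxopenta-1,3-dien-1-yl]oxiran-2-yl]propan-2-olate | C[C@@H](O[Li])C[C@H]1O[C@@H]1/C=C/C=C/C(=O)N(C)OC | intermediate
17 | trilithium adduct: lithium 4,6-bis[(tert-butyldimethylsilyl)oxy]-3-chloro-2-[(3E,5E)-2-(lithiooxy)-2-[methoxy(methyl)amino]-6-[(2R,3R)-3-[(2R)-2-(lithiooxy)propyl]oxiran-2-yl]hexa-3,5-dien-1-yl]benzoate | C[C@@H](O[Li])C[C@H]1O[C@@H]1/C=C/C=C/C(O[Li])(N(C)OC)Cc1c(Cl)c(O[Si](C)(C)C(C)(C)C)cc(O[Si](C)(C)C(C)(C)C)c1C(=O)O[Li] | intermediate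
18 | 4,6-bis[(tert-butyldimethylsilyl)oxy]-3-chloro-2-[(3E,5E)-6-[(2R,3R)-3-[(2R)-2-hydroxypropyl]oxiran-2-yl]-2-oxohexa-3,5-dien-1-yl]benzoic acid | C[C@@H](O)C[C@H]1O[C@@H]1/C=C/C=C/C(=O)Cc1c(Cl)c(O[Si](C)(C)C(C)(C)C)cc(O[Si](C)(C)C(C)(C)C)c1C(=O)O | intermediate
19 | 6,8-bis[(tert-butyldimethylsilyl)oxy]-5-chloro-3-[(1E,3E)-4-[(2S,3R,5R)-3-hydroxy-5-methyloxolan-2-yl]buta-1,3-dien-1-yl]-1H-isochromen-1-one | C[C@@H]1C[C@@H](O)[C@H](/C=C/C=C/c2cc3c(Cl)c(O[Si](C)(C)C(C)(C)C)cc(O[Si](C)(C)C(C)(C)C)c3c(=O)o2)O1 | intermediate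
20 | 5-chloro-6,8-dihydroxy-3-[(1E,3E)-4-[(2S,3R,5R)-3-hydroxy-5-methyloxolan-2-yl]buta-1,3-dien-1-yl]-1H-isochromen-1-one | C[C@@H]1C[C@@H](O)[C@H](/C=C/C=C/c2cc3c(Cl)c(O)cc(O)c3c(=O)o2)O1 | target

**Step count and risks**

Total steps: 8. Longest linear sequence: 6 (steps 3, 4, 5, 6, 7, 8; 5 → 7 → 9 → 12 → 14 → 19 → 20).

Most likely to fail, first: step 7. The dianion of a hindered, electron-rich acid may form poorly or add in a conjugate sense to the dienamide, and the one-flask acid stage has no direct precedent. The fallback sets out from 2, uses 14 as made, and comes back at 20. Mitsunobu esterification of 2 with 2-(trimethylsilyl)ethanol (PPh3, DIAD, THF) gives 2-(trimethylsilyl)ethyl 3-chloro-4,6-dihydroxy-2-methylbenzoate F1. TBSCl and imidazole give 2-(trimethylsilyl)ethyl 4,6-bis[(tert-butyldimethylsilyl)oxy]-3-chloro-2-methylbenzoate F2. Its ester-stabilised benzylic anion (LiN(iPr)2, THF, −78 °C), the well-used resorcylate toluate anion, is acylated by 16 and quenched with aq NH4Cl to give the isolated keto ester 2-(trimethylsilyl)ethyl 4,6-bis[(tert-butyldimethylsilyl)oxy]-3-chloro-2-[(3E,5E)-6-[(2R,3R)-3-[(2R)-2-hydroxypropyl]oxiran-2-yl]-2-oxohexa-3,5-dien-1-yl]benzoate F3. Bu4NF (THF, 0 °C to rt) removes the ester and both silyl ethers to give the free seco acid 3-chloro-4,6-dihydroxy-2-[(3E,5E)-6-[(2R,3R)-3-[(2R)-2-hydroxypropyl]oxiran-2-yl]-2-oxohexa-3,5-dien-1-yl]benzoic acid F4. Acidification with CSA over 4 Å molecular sieves then closes both rings and gives 20 directly, so step 8 is not needed.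

Second: step 5. The epoxy aldehyde is sensitive, over-oxidation of the product enal is possible, and the facial outcome rests on the catalyst model rather than on a checked literature assignment. The fallback sets out from 5 and comes back at 11. Opening of 5 with dilithiated propargyl alcohol (LiNH2, liquid NH3) gives (5R)-hex-2-yne-1,5-diol F5. Reduction with NaAlH2(OCH2CH2OMe)2 in THF gives (2E,5R)-hex-2-ene-1,5-diol F6. Sharpless epoxidation (Ti(OiPr)4, D-(−)-diisopropyl tartrate, t-BuOOH, 4 Å molecular sieves, CH2Cl2, −20 °C) gives [(2R,3R)-3-[(2R)-2-hydroxypropyl]oxiran-2-yl]methanol F7 with reagent-controlled configuration. Primary-selective oxidation (TEMPO, PhI(OAc)2, CH2Cl2) gives 11, which is then treated with 10 as in step 5.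

Third: step 1. Over-chlorination or chlorination at the carbon between the two hydroxyls would be hard to separate at the acid stage. The fallback sets out from 1 and comes back at 2. Chlorination of the aldehyde with SO2Cl2 (Et2O, 0 °C) gives 3-chloro-4,6-dihydroxy-2-methylbenzaldehyde F8, which is purified and then oxidised under scavenged Pinnick conditions (NaClO2, NaH2PO4, 2-methylbut-2-ene, t-BuOH/H2O) to 2.

Further compounds
F1 | step 7 | 2-(trimethylsilyl)ethyl 3-chloro-4,6-dihydroxy-2-methylbenzoate | Cc1c(Cl)c(O)cc(O)c1C(=O)OCC[Si](C)(C)C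
F2 | step 7 | 2-(trimethylsilyl)ethyl 4,6-bis[(tert-butyldimethylsilyl)oxy]-3-chloro-2-methylbenzoate | Cc1c(Cl)c(O[Si](C)(C)C(C)(C)C)cc(O[Si](C)(C)C(C)(C)C)c1C(=O)OCC[Si](C)(C)C
F3 | step 7 | 2-(trimethylsilyl)ethyl 4,6-bis[(tert-butyldimethylsilyl)oxy]-3-chloro-2-[(3E,5E)-6-[(2R,3R)-3-[(2R)-2-hydroxypropyl]oxiran-2-yl]-2-oxohexa-3,5-dien-1-yl]benzoate | C[C@@H](O)C[C@H]1O[C@@H]1/C=C/C=C/C(=O)Cc1c(Cl)c(O[Si](C)(C)C(C)(C)C)cc(O[Si](C)(C)C(C)(C)C)c1C(=O)OCC[Si](C)(C)C
F4 | step 7 | 3-chloro-4,6-dihydroxy-2-[(3E,5E)-6-[(2R,3R)-3-[(2R)-2-hydroxypropyl]oxiran-2-yl]-2-oxohexa-3,5-dien-1-yl]benzoic acid | C[C@@H](O)C[C@H]1O[C@@H]1/C=C/C=C/C(=O)Cc1c(Cl)c(O)cc(O)c1C(=O)O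
F5 | step 5 | (5R)-hex-2-yne-1,5-diol | C[C@@H](O)CC#CCO
F6 | step 5 | (2E,5R)-hex-2-ene-1,5-diol | C[C@@H](O)C/C=C/CO
F7 | step 5 | [(2R,3R)-3-[(2R)-2-hydroxypropyl]oxiran-2-yl]methanol | C[C@@H](O)C[C@H]1O[C@@H]1CO
F8 | step 1 | 3-chloro-4,6-dihydroxy-2-methylbenzaldehyde | Cc1c(Cl)c(O)cc(O)c1C=O
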